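**Plan**

- Retrosynthetic cuts: the carbamate and the three O–Si bonds; C8–CH3; the C8=C9 olefin, traced back to a ring alkyne and cut at C8≡C9; then N–aryl, C3–C4, C6–C7, C9–C10, C11–C12 and aryl–C15.
- Enabling feature: in the 19-membered ansa ring (lactam N, C1–C15, three benzene carbons) C7 carries oxygen and its neighbour C8 is the methyl-bearing carbon of the E C8=C9 olefin. This O–C7–C8(CH3)=C9 array is what a ring alkyne C8≡C9 with a C7 hydroxyl gives after directed trans-hydrostannation and methylation, so the ring can be closed as an alkyne with no olefin geometry at stake.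
- Forward order: east chain aryl–C15, then C11–C12, then C9–C10; west chain C6–C7, then C3–C4; union at N–aryl; the single ring closure at C8≡C9; then C8–CH3, carbamate, desilylation.
- Stereochemistry: C14 is bought. C12 comes from Noyori transfer hydrogenation and is passed to C11 and C10 by a matched Sharpless epoxidation and an invertive epoxide opening. C6 and C7 come together from one Brown (Z)-γ-methoxyallylboration. 2E comes from syn-carboalumination, 8E from trans-hydrostannation and retentive Stille coupling.

Key step: step 20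

Remark: atoms are numbered as in the ansamycins (C1 lactam carbonyl to C15 benzylic carbon); the given structure is read as (6S,7S,10S,11R,12S,14R) with 2E and 8E olefins, and every reagent antipode below is chosen for that enantiomer.

**Route**

Step 1
Reactants: 1 4-bromo-2-iodophenol
Product: 2 (4-bromo-2-iodophenoxy)triisopropylsilane
Conditions: TIPSCl, imidazole, DMF, rt
Reagents that add atoms: triisopropylsilyl chloride, CC(C)[Si](Cl)(C(C)C)C(C)C
Why: Imidazole-mediated O-silylation of a phenol is routine, and the bulky TIPS ether is chosen because it should withstand the Grignard, hydride, Lewis acid and hot carbonate steps that follow and fall only to fluoride at the end.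

Step 2
Reactants: 3 (R)-methyl hydrogen 3-methylglutarate
Product: 4 N-hydroxyphthalimide ester of 3 (1,3-dioxoisoindolin-2-yl methyl 3-methylpentanedioate; configuration of 3 unchanged; CIP label S)
Conditions: N-hydroxyphthalimide, DIC, DMAP (cat.), CH2Cl2, rt
Reagents that add atoms: N-hydroxyphthalimide, ON1C(=O)c2ccccc2C1=O
Why: Carbodiimide (Steglich-type) esterification activates only the free acid as a redox-active ester, and the C14 stereocentre, which is beta to both carbonyls, cannot epimerise.

Step 3
Reactants: 2 (4-bromo-2-iodophenoxy)triisopropylsilane; 4 N-hydroxyphthalimide ester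
Product: 5 methyl (3R)-4-[5-bromo-2-(triisopropylsilyloxy)phenyl]-3-methylbutanoate
Conditions: NiBr2(dme) (10 mol%), 4,4'-di-tert-butyl-2,2'-bipyridine, Zn dust, DMA, rt
Reagents that add atoms: none
Why: Nickel-catalysed decarboxylative reductive cross-electrophile coupling, in which zerovalent nickel inserts into the C–I bond much faster than into C–Br, the zinc-reduced phthalimide ester fragments with loss of CO2 to a primary alkyl radical that is captured at nickel, and reductive elimination joins the former carboxyl-bearing CH2 (C15) to the arene without touching C14.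

Step 4
Reactants: 5 aryl ester
Product: 6 (3R)-4-[5-bromo-2-(triisopropylsilyloxy)phenyl]-N-methoxy-N,3-dimethylbutanamide
Conditions: MeNHOMe·HCl, i-PrMgCl, THF, −20 °C
Reagents that add atoms: N,O-dimethylhydroxylamine hydrochloride, CNOC.Cl
Why: Weinreb amide synthesis by aminolysis of the methyl ester with the chloromagnesium amide formed in the flask, run cold so that bromine–magnesium exchange at the electron-rich aryl bromide does not compete.

Step 5
Reactants: 6 Weinreb amide; 7 propyne
Product: 9 (6R)-7-[5-bromo-2-(triisopropylsilyloxy)phenyl]-6-methylhept-2-yn-4-one, via 1-propynylmagnesium bromide 8 (not isolated)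
Conditions: 7, EtMgBr, THF, 0 °C; then 6, 0 °C to rt
Reagents that add atoms: none
Why: Acylation of an alkynyl Grignard reagent by a Weinreb amide stops at the ynone because the chelated tetrahedral adduct persists until aqueous work-up, which forms the C11–C12 bond.

Step 6
Reactants: 9 ynone
Product: 10 (4S,6R)-7-[5-bromo-2-(triisopropylsilyloxy)phenyl]-6-methylhept-2-yn-4-ol
Conditions: Ru[(S,S)-TsDPEN](p-cymene) (2 mol%), i-PrOH, rt
Reagents that add atoms: none
Why: Noyori asymmetric transfer hydrogenation of an ynone, in which the (S,S)-TsDPEN ruthenium hydride hands hydride and proton to the carbonyl face that leads to the (S)-propargylic alcohol (the alkyne takes the place that the aryl group has in acetophenone-type substrates), so that C12 is set by the catalyst and not by remote C14.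

Step 7
Reactants: 10 propargylic alcohol
Product: 11 (2E,4S,6R)-7-[5-bromo-2-(triisopropylsilyloxy)phenyl]-6-methylhept-2-en-4-ol
Conditions: NaAlH2(OCH2CH2OMe)2 (Red-Al), THF, 0 °C to rt; aq. KNaC4H4O6
Reagents that add atoms: none
Why: Alkoxide-directed trans-hydroalumination of the propargylic alcohol followed by protonolysis should give the E-allylic alcohol only, and aryl bromide, aryl silyl ether and C12 are not affected under these mild conditions.

Step 8
Reactants: 11 E-allylic alcohol
Product: 12 (1S,3R)-4-[5-bromo-2-(triisopropylsilyloxy)phenyl]-3-methyl-1-[(2S,3S)-3-methyloxiran-2-yl]butan-1-ol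
Conditions: Ti(OiPr)4 (20 mol%), L-(+)-diisopropyl tartrate (24 mol%), t-BuOOH, 4 Å MS, CH2Cl2, −20 °C
Reagents that add atoms: tert-butyl hydroperoxide, CC(C)(C)OO
Why: Sharpless asymmetric epoxidation used in its matched sense: an (S)-configured E-allylic alcohol of this type is the fast-reacting partner of the L-(+)-tartrate titanium catalyst, which delivers oxygen to the olefin face that gives the anti (erythro) epoxy alcohol, so C11 and the trans-related C10 are fixed relative to C12.

Step 9
Reactants: 12 epoxy alcohol
Product: 13 (2R,3S)-2-{(1S,3R)-4-[5-bromo-2-(triisopropylsilyloxy)phenyl]-1-methoxy-3-methylbutyl}-3-methyloxirane (methyl ether of 12; only the CIP label of the oxirane carbon next to C12 changes)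
Conditions: MeOTf, 2,6-di-tert-butyl-4-methylpyridine, CH2Cl2, 0 °C to rt
Reagents that add atoms: methyl triflate, COS(=O)(=O)C(F)(F)F
Why: O-Methylation with methyl triflate and a hindered, non-nucleophilic pyridine alkylates the hydroxyl without ever forming the alkoxide, so epoxide migration (Payne rearrangement) is excluded and C12 keeps its configuration.

Step 10
Reactants: 13 epoxy methyl ether; 7 propyne
Product: 15 (4S,5R,6S,8R)-9-[5-bromo-2-(triisopropylsilyloxy)phenyl]-6-methoxy-4,8-dimethylnon-2-yn-5-ol, via 1-propynyllithium 14 (not isolated)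
Conditions: 7, n-BuLi, THF, −78 °C; BF3·OEt2; then 13, −78 °C
Reagents that add atoms: none
Why: Boron trifluoride-promoted SN2 opening of an epoxide by an alkynyllithium occurs with inversion at the methyl-bearing C10, the epoxide carbon that is less hindered and further from the electron-withdrawing C12 methoxy group, which places the C10 methyl syn to the C11 hydroxyl and attaches C9 with its ethylidyne end group.

Step 11
Reactants: 15 homopropargylic alcohol
Product: 16 tert-butyl{[(4S,5R,6S,8R)-9-[5-bromo-2-(triisopropylsilyloxy)phenyl]-6-methoxy-4,8-dimethylnon-2-yn-5-yl]oxy}dimethylsilane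
Conditions: TBSOTf, 2,6-lutidine, CH2Cl2, −78 to 0 °C
Reagents that add atoms: tert-butyldimethylsilyl triflate, CC(C)(C)[Si](C)(C)OS(=O)(=O)C(F)(F)F
Why: Silyl triflate silylation caps the hindered secondary C11 hydroxyl as a TBS ether, which is needed so that later only the C7 hydroxyl is free to direct the hydrostannation and to take the carbamate.

Step 12
Reactants: 17 allyl methyl ether; 18 but-2-ynal
Product: 21 (3S,4S)-3-methoxyhept-1-en-5-yn-4-ol, via (Z)-3-methoxyallyllithium 19 (not isolated), via (Z)-(3-methoxyallyl)diisopinocampheylborane 20 (not isolated)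
Conditions: 17, s-BuLi, THF, −78 °C; (+)-Ipc2BOMe [from (−)-α-pinene]; BF3·OEt2 then 18, −78 °C; NaOH, H2O2
Reagents that add atoms: none
Why: Brown asymmetric γ-alkoxyallylboration, in which the internally chelated Z-lithio ether is transferred to boron and adds through a closed chair transition state, so the Z geometry becomes the syn C6-methoxy/C7-hydroxy relationship and the isopinocampheyl groups derived from (−)-α-pinene choose the aldehyde face that gives the (3S,4S) isomer.

Step 13
Reactants: 21 (3S,4S)-3-methoxyhept-1-en-5-yn-4-ol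
Product: 22 triethyl{[(3S,4S)-3-methoxyhept-1-en-5-yn-4-yl]oxy}silane
Conditions: TESCl, imidazole, DMF, 0 °C
Reagents that add atoms: triethylsilyl chloride, CC[Si](Cl)(CC)CC
Why: Standard silylation gives a TES ether that masks the propargylic hydroxyl during the hydroboration, copper and molybdenum chemistry and can later be removed beside TBS and TIPS.

Step 14
Reactants: 23 propargyl alcohol
Product: 25 (E)-3-iodo-2-methylprop-2-en-1-ol, via alkenylalane 24 (not isolated)
Conditions: AlMe3, Cp2ZrCl2 (25 mol%), CH2Cl2, 0 °C to rt; then I2, THF, −30 to 0 °C; aq. K2CO3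
Reagents that add atoms: trimethylaluminium, C[Al](C)C; iodine, [I][I]
Why: Negishi zirconium-catalysed carboalumination adds methyl and aluminium syn across the alkyne with methyl on the internal carbon, and iodinolysis of the C–Al bond with retention gives the E-iodoalkene that later fixes the C2=C3 geometry.

Step 15
Reactants: 25 (E)-3-iodo-2-methylprop-2-en-1-ol
Product: 26 (E)-3-iodo-2-methylprop-2-enal
Conditions: MnO2, CH2Cl2, rt
Reagents that add atoms: none
Why: Heterogeneous MnO2 oxidation is selective for allylic alcohols, stops at the enal and leaves the alkenyl iodide and its geometry intact.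

Step 16
Reactants: 26 (E)-3-iodo-2-methylprop-2-enal
Product: 27 (E)-3-iodo-2-methylprop-2-enoic acid
Conditions: NaClO2, NaH2PO4, 2-methyl-2-butene, t-BuOH/H2O, 0 °C to rt
Reagents that add atoms: sodium chlorite, [Na+].[O-]Cl=O
Why: Pinnick oxidation converts the enal into the acid under buffered conditions while 2-methyl-2-butene traps hypochlorite, so the iodoalkene is not attacked.

Step 17
Reactants: 27 (E)-3-iodo-2-methylprop-2-enoic acid
Product: 29 (E)-3-iodo-2-methylprop-2-enamide, via mixed isobutyl carbonic anhydride 28 (not isolated)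
Conditions: i-BuOCOCl, N-methylmorpholine, THF, −15 °C; then aq. NH3
Reagents that add atoms: ammonia, N
Why: Mixed-anhydride activation followed by ammonolysis gives the primary amide at low temperature, where attack at the activated carbonyl is much faster than conjugate addition–elimination at the iodine-bearing carbon.

Step 18
Reactants: 22 TES ether; 29 (E)-3-iodo-2-methylprop-2-enamide
Product: 31 (2E,6S,7S)-6-methoxy-2-methyl-7-(triethylsilyloxy)dec-2-en-8-ynamide, via B-alkyl-9-BBN adduct 30 (not isolated)
Conditions: 9-BBN, THF, 0 °C to rt; then 29, Pd(dppf)Cl2 (5 mol%), AsPh3, Cs2CO3, DMF/H2O, rt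
Reagents that add atoms: none
Why: 9-BBN hydroborates the monosubstituted olefin anti-Markovnikov far faster than the internal alkyne, and B-alkyl Suzuki–Miyaura coupling of the resulting borane with the alkenyl iodide forms C3–C4 with retention of the E geometry in the presence of the primary amide.

Step 19
Reactants: 16 east aryl bromide; 31 west primary amide
Product: 32 (2E,6S,7S)-N-{3-[(2R,4S,5R,6S)-5-(tert-butyldimethylsilyloxy)-4-methoxy-2,6-dimethylnon-7-yn-1-yl]-4-(triisopropylsilyloxy)phenyl}-6-methoxy-2-methyl-7-(triethylsilyloxy)dec-2-en-8-ynamide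
Conditions: CuI (20 mol%), N,N'-dimethylethylenediamine, K2CO3, toluene, 110 °C
Reagents that add atoms: none
Why: Goldberg amidation (copper/diamine-catalysed N-arylation of a primary amide) joins the two halves at the unhindered aryl bromide, and the internal alkynes, the enamide olefin and the three silyl ethers tolerate anhydrous carbonate in hot toluene.

Step 20
Reactants: 32 acyclic anilide diyne
Product: 33 19-membered ansa-lactam with a C8≡C9 triple bond (2E; 6-OMe; 7-OTES; 10-Me; 11-OTBS; 12-OMe; 14-Me; aryl OTIPS; 6S,7S,10S,11R,12S,14R)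
Conditions: [Mo(≡C-C6H4-4-OMe)(OSiPh3)3] (15 mol%), 5 Å MS, toluene (0.002 M), 80 °C
Reagents that add atoms: none
Why: The Mo≡C unit and the triple bond at one end of the diyne combine in a formal [2+2] step to a molybdenacyclobutadiene, which opens in the other sense to expel the ethylidyne end group and leave the chain bound to molybdenum as a new alkylidyne; the same two-stage exchange at the remote alkyne of the same molecule joins C8 to C9 by a triple bond and releases the two end groups as 2-butyne. The closest known reaction type is ring-closing alkyne metathesis of functionalised methyl-capped diynes with molybdenum alkylidyne triarylsilanolate catalysts, which is established for macrocycles carrying a silyl-protected propargylic alcohol. The 19-membered meta-bridged anilide ring closes by end-to-end macrocyclisation with the new C8≡C9 bond inside the ring, and since an alkyne is linear the closure creates neither a stereocentre nor an olefin geometry. The step needs alkyne-over-alkene chemoselectivity, which this catalyst class provides because the alkylidyne does not engage the conjugated C2=C3 olefin, the anilide N–H or the ethers, and all hydroxyl groups are silylated. It also needs ring closure to win over oligomerisation, which is secured by high dilution, by the small methyl end groups and by 5 Å molecular sieves that absorb 2-butyne and make the closure irreversible. The congested trisubstituted olefin between C7 and C10 is thereby never formed in a cyclisation that would have to decide its geometry.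

Step 21
Reactants: 33 macrocyclic alkyne
Product: 34 C7 alcohol of 33 (macrocyclic propargylic alcohol; 11-OTBS and aryl OTIPS kept)
Conditions: PPTS (cat.), MeOH/CH2Cl2, 0 °C
Reagents that add atoms: none
Why: Acid-catalysed methanolysis of silyl ethers distinguishes sharply by bulk, so the TES ether at C7 should be cleaved while the hindered secondary TBS ether and the aryl TIPS ether stay.

Step 22
Reactants: 34 macrocyclic propargylic alcohol
Product: 35 C8-tributylstannyl allylic alcohol (C8=C9 olefin with C7 and C10 trans; 8Z and 7R by CIP because tin outranks carbon; no change in space at C7)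
Conditions: Bu3SnH, [Cp*RuCl]4 (5 mol%), CH2Cl2, rt
Reagents that add atoms: tributyltin hydride, CCCC[SnH](CCCC)CCCC
Why: Hydroxyl-directed ruthenium-catalysed trans-hydrostannation, in which a hydrogen bond from the C7 hydroxyl (the only free one) to the chloride on ruthenium steers tin to the proximal alkyne carbon C8 and hydrogen to C9 from opposite sides, so C7 and C10 lie trans across the new olefin; the conjugated C2=C3 olefin is inert.

Step 23
Reactants: 35 alkenylstannane
Product: 36 C8-methyl allylic alcohol (2E,8E; free 7-OH; 11-OTBS; aryl OTIPS; 6S,7S,10S,11R,12S,14R)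
Conditions: MeI, Pd(PPh3)4, Cu(O2C-C4H3S) [copper thiophene-2-carboxylate], [NBu4][Ph2PO2], DMF, rt
Reagents that add atoms: iodomethane, CI
Why: Copper-assisted Stille coupling of an alkenylstannane with methyl iodide (tin-to-copper exchange by the copper carboxylate, tin removed as its phosphinate) replaces tin by methyl with retention under base-free conditions that tolerate the neighbouring free hydroxyl, giving the E-trisubstituted C8=C9 olefin.

Step 24
Reactants: 36 C8-methyl allylic alcohol
Product: 38 C7 primary carbamate with 11-OTBS and aryl OTIPS, via N-trichloroacetyl carbamate 37 (not isolated)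
Conditions: Cl3CC(O)NCO, CH2Cl2, 0 °C; then neutral Al2O3, rt
Reagents that add atoms: trichloroacetyl isocyanate, O=C=NC(=O)C(Cl)(Cl)Cl
Why: Carbamoylation by addition of the C7 hydroxyl to the highly electrophilic acyl isocyanate and removal of the trichloroacetyl group on neutral alumina is the standard route to a primary carbamate, proceeds with retention at C7 and does not involve the much less nucleophilic anilide N–H.

Step 25
Reactants: 38 bis-silylated carbamate
Product: 39 target CNP0544610.1
Conditions: HF·pyridine, pyridine/THF, 0 °C to rt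
Reagents that add atoms: none
Why: Fluoride-mediated desilylation with buffered HF·pyridine should remove the secondary TBS ether and the aryl TIPS ether, while carbamate, lactam, methyl ethers and both trisubstituted olefins are stable to it.

**Compound list**

1 | 4-bromo-2-iodophenol | Oc1ccc(Br)cc1I | starting material
2 | (4-bromo-2-iodophenoxy)triisopropylsilane | CC(C)[Si](Oc1ccc(Br)cc1I)(C(C)C)C(C)C | intermediate
3 | (R)-methyl hydrogen 3-methylglutarate | COC(=O)C[C@H](C)CC(=O)O | starting material
4 | N-hydroxyphthalimide ester of 3 (CIP label S, configuration unchanged) | COC(=O)C[C@H](C)CC(=O)ON1C(=O)c2ccccc2C1=O | intermediate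
5 | methyl (3R)-4-[5-bromo-2-(triisopropylsilyloxy)phenyl]-3-methylbutanoate | COC(=O)C[C@H](C)Cc1cc(Br)ccc1O[Si](C(C)C)(C(C)C)C(C)C | intermediate
6 | (3R)-4-[5-bromo-2-(triisopropylsilyloxy)phenyl]-N-methoxy-N,3-dimethylbutanamide | CON(C)C(=O)C[C@H](C)Cc1cc(Br)ccc1O[Si](C(C)C)(C(C)C)C(C)C | intermediate
7 | propyne | CC#C | starting material
8 | 1-propynylmagnesium bromide | CC#C[Mg]Br | intermediate
9 | (6R)-7-[5-bromo-2-(triisopropylsilyloxy)phenyl]-6-methylhept-2-yn-4-one | CC#CC(=O)C[C@H](C)Cc1cc(Br)ccc1O[Si](C(C)C)(C(C)C)C(C)C | intermediate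
10 | (4S,6R)-7-[5-bromo-2-(triisopropylsilyloxy)phenyl]-6-methylhept-2-yn-4-ol | CC#C[C@@H](O)C[C@H](C)Cc1cc(Br)ccc1O[Si](C(C)C)(C(C)C)C(C)C | intermediate
11 | (2E,4S,6R)-7-[5-bromo-2-(triisopropylsilyloxy)phenyl]-6-methylhept-2-en-4-ol | C/C=C/[C@@H](O)C[C@H](C)Cc1cc(Br)ccc1O[Si](C(C)C)(C(C)C)C(C)C | intermediate
12 | (1S,3R)-4-[5-bromo-2-(triisopropylsilyloxy)phenyl]-3-methyl-1-[(2S,3S)-3-methyloxiran-2-yl]butan-1-ol | C[C@@H]1O[C@H]1[C@@H](O)C[C@H](C)Cc1cc(Br)ccc1O[Si](C(C)C)(C(C)C)C(C)C | intermediate
13 | (2R,3S)-2-{(1S,3R)-4-[5-bromo-2-(triisopropylsilyloxy)phenyl]-1-methoxy-3-methylbutyl}-3-methyloxirane | C[C@@H]1O[C@H]1[C@@H](OC)C[C@H](C)Cc1cc(Br)ccc1O[Si](C(C)C)(C(C)C)C(C)C | intermediate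
14 | 1-propynyllithium | [Li]C#CC | intermediate
15 | (4S,5R,6S,8R)-9-[5-bromo-2-(triisopropylsilyloxy)phenyl]-6-methoxy-4,8-dimethylnon-2-yn-5-ol | CC#C[C@H](C)[C@@H](O)[C@@H](OC)C[C@H](C)Cc1cc(Br)ccc1O[Si](C(C)C)(C(C)C)C(C)C | intermediate
16 | TBS ether of 15 (east half, C9–C15 with aryl bromide) | CC#C[C@H](C)[C@@H](O[Si](C)(C)C(C)(C)C)[C@@H](OC)C[C@H](C)Cc1cc(Br)ccc1O[Si](C(C)C)(C(C)C)C(C)C | intermediate
17 | allyl methyl ether | C=CCOC | starting material
18 | but-2-ynal | CC#CC=O | starting material
19 | (Z)-3-methoxyallyllithium | CO/C=C\C[Li] | intermediate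
20 | (Z)-(3-methoxyallyl)diisopinocampheylborane, Ipc groups from (−)-α-pinene | CO/C=C\CB([C@H]1C[C@H]2C[C@@H]([C@@H]1C)C2(C)C)[C@H]1C[C@H]2C[C@@H]([C@@H]1C)C2(C)C | intermediate
21 | (3S,4S)-3-methoxyhept-1-en-5-yn-4-ol | C=C[C@H](OC)[C@@H](O)C#CC | intermediate
22 | triethyl{[(3S,4S)-3-methoxyhept-1-en-5-yn-4-yl]oxy}silane | C=C[C@H](OC)[C@@H](O[Si](CC)(CC)CC)C#CC | intermediate
23 | propargyl alcohol | C#CCO | starting material
24 | (E)-alkenylalane from carboalumination, as its dimethylaluminium alkoxide | C[Al](C)OC/C(C)=C/[Al](C)C | intermediate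
25 | (E)-3-iodo-2-methylprop-2-en-1-ol | OC/C(C)=C/I | intermediate
26 | (E)-3-iodo-2-methylprop-2-enal | O=C/C(C)=C/I | intermediate
27 | (E)-3-iodo-2-methylprop-2-enoic acid | OC(=O)/C(C)=C/I | intermediate
28 | mixed isobutyl carbonic anhydride of 27 | CC(C)COC(=O)OC(=O)/C(C)=C/I | intermediate
29 | (E)-3-iodo-2-methylprop-2-enamide | NC(=O)/C(C)=C/I | intermediate
30 | B-alkyl-9-BBN adduct of 22 | C1CCC2CCCC1B2CC[C@H](OC)[C@@H](O[Si](CC)(CC)CC)C#CC | intermediate
31 | (2E,6S,7S)-6-methoxy-2-methyl-7-(triethylsilyloxy)dec-2-en-8-ynamide | NC(=O)/C(C)=C/CC[C@H](OC)[C@@H](O[Si](CC)(CC)CC)C#CC | intermediate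
32 | acyclic anilide diyne (N-aryl amide from 16 and 31) | CC#C[C@H](C)[C@@H](O[Si](C)(C)C(C)(C)C)[C@@H](OC)C[C@H](C)Cc1cc(ccc1O[Si](C(C)C)(C(C)C)C(C)C)NC(=O)/C(C)=C/CC[C@H](OC)[C@@H](O[Si](CC)(CC)CC)C#CC | intermediate
33 | 19-membered ansa-lactam cycloalkyne (C8≡C9; 7-OTES, 11-OTBS, aryl OTIPS) | CO[C@H]1C[C@H](C)Cc2cc(ccc2O[Si](C(C)C)(C(C)C)C(C)C)NC(=O)/C(C)=C/CC[C@H](OC)[C@@H](O[Si](CC)(CC)CC)C#C[C@H](C)[C@H]1O[Si](C)(C)C(C)(C)C | intermediate
34 | macrocyclic propargylic alcohol (free 7-OH) | CO[C@H]1C[C@H](C)Cc2cc(ccc2O[Si](C(C)C)(C(C)C)C(C)C)NC(=O)/C(C)=C/CC[C@H](OC)[C@@H](O)C#C[C@H](C)[C@H]1O[Si](C)(C)C(C)(C)C | intermediate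
35 | C8-tributylstannyl macrocyclic allylic alcohol (C7 and C10 trans) | CO[C@H]1C[C@H](C)Cc2cc(ccc2O[Si](C(C)C)(C(C)C)C(C)C)NC(=O)/C(C)=C/CC[C@H](OC)[C@@H](O)/C([Sn](CCCC)(CCCC)CCCC)=C/[C@H](C)[C@H]1O[Si](C)(C)C(C)(C)C | intermediate
36 | C8-methyl macrocyclic allylic alcohol (2E,8E) | CO[C@H]1C[C@H](C)Cc2cc(ccc2O[Si](C(C)C)(C(C)C)C(C)C)NC(=O)/C(C)=C/CC[C@H](OC)[C@@H](O)/C(C)=C/[C@H](C)[C@H]1O[Si](C)(C)C(C)(C)C | intermediate
37 | N-trichloroacetyl carbamate at C7 | CO[C@H]1C[C@H](C)Cc2cc(ccc2O[Si](C(C)C)(C(C)C)C(C)C)NC(=O)/C(C)=C/CC[C@H](OC)[C@@H](OC(=O)NC(=O)C(Cl)(Cl)Cl)/C(C)=C/[C@H](C)[C@H]1O[Si](C)(C)C(C)(C)C | intermediate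
38 | C7 primary carbamate with 11-OTBS and aryl OTIPS | CO[C@H]1C[C@H](C)Cc2cc(ccc2O[Si](C(C)C)(C(C)C)C(C)C)NC(=O)/C(C)=C/CC[C@H](OC)[C@@H](OC(N)=O)/C(C)=C/[C@H](C)[C@H]1O[Si](C)(C)C(C)(C)C | intermediate
39 | CNP0544610.1, (2E,8E;6S,7S,10S,11R,12S,14R) ansa-lactam | CO[C@H]1C[C@H](C)Cc2cc(ccc2O)NC(=O)/C(C)=C/CC[C@H](OC)[C@@H](OC(N)=O)/C(C)=C/[C@H](C)[C@H]1O | target

**Summary**

Total step count: 25.
Longest linear sequence: 17 steps (steps 1, 3–11 and 19–25, from 1 to 39).

Steps most likely to fail:

Step 3. Oxidative addition at the iodide crowded by the ortho silyloxy group may be slow, so the alkyl radical could be lost to reduction or dimerisation, and the C–Br bond could begin to react. The fallback makes the same bond with the roles reversed and sets out from 3 and 2. Acid 3 is converted by photochemical iododecarboxylation (PhI(OAc)2, I2, hν, 1,2-dichloroethane) into methyl (S)-4-iodo-3-methylbutanoate F1. Zinc insertion (Zn dust, LiCl, THF) gives (S)-(4-methoxy-2-methyl-4-oxobutyl)zinc iodide F2. A palladium-catalysed Negishi coupling with 2 (Pd(OAc)2, SPhos, THF, rt), which discriminates cleanly between C–I and C–Br, comes back to the route at 5.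

Step 20. Ring closure may lose out to intermolecular metathesis, or the alkylidyne may engage only slowly two alkynes that are both branched at the propargylic carbon, or it may be held up by the anilide. The fallback moves the ring closure to the C–N bond and sets out from 16 and 22. Alkyne cross-metathesis of 16 with an excess of the cheap ether 22 (same molybdenum alkylidyne, 5 Å MS, concentrated toluene) gives the acyclic C8≡C9 alkyne F3. Hydroboration of its vinyl group with 9-BBN gives the B-alkyl-9-BBN adduct F4, which is coupled with 29 under the conditions of step 18 to the seco amide aryl bromide F5. Intramolecular Goldberg amidation under dilution (CuI, N,N'-dimethylethylenediamine, K2CO3, toluene, 110 °C), a macrolactamisation known for benzenoid ansa-lactams of this ring size, comes back to the route at 33.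

Step 23. Protodestannation may outrun the slow transmetalation of a hindered alkenylstannane that sits next to a free hydroxyl. The fallback reverses the polarity of the coupling and sets out from 35. Iododestannylation with I2 in CH2Cl2 at 0 °C proceeds with retention to the C8 alkenyl iodide F6. Negishi methylation (ZnMe2 in excess, Pd(P(t-Bu)3)2, THF, rt), which tolerates the zinc alkoxide and amidate formed in the flask, comes back to the route at 36.

Further compounds
F1 | step 3 | methyl (S)-4-iodo-3-methylbutanoate | COC(=O)C[C@H](C)CI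
F2 | step 3 | (S)-(4-methoxy-2-methyl-4-oxobutyl)zinc iodide | COC(=O)C[C@H](C)C[Zn]I
F3 | step 20 | acyclic C8≡C9 alkyne from cross-metathesis of 16 and 22 | C=C[C@H](OC)[C@@H](O[Si](CC)(CC)CC)C#C[C@H](C)[C@@H](O[Si](C)(C)C(C)(C)C)[C@@H](OC)C[C@H](C)Cc1cc(Br)ccc1O[Si](C(C)C)(C(C)C)C(C)C
F4 | step 20 | B-alkyl-9-BBN adduct of F3 | C1CCC2CCCC1B2CC[C@H](OC)[C@@H](O[Si](CC)(CC)CC)C#C[C@H](C)[C@@H](O[Si](C)(C)C(C)(C)C)[C@@H](OC)C[C@H](C)Cc1cc(Br)ccc1O[Si](C(C)C)(C(C)C)C(C)C
F5 | step 20 | seco amide aryl bromide with C8≡C9 alkyne | NC(=O)/C(C)=C/CC[C@H](OC)[C@@H](O[Si](CC)(CC)CC)C#C[C@H](C)[C@@H](O[Si](C)(C)C(C)(C)C)[C@@H](OC)C[C@H](C)Cc1cc(Br)ccc1O[Si](C(C)C)(C(C)C)C(C)C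
F6 | step 23 | C8-iodo macrocyclic allylic alcohol (C7 and C10 trans) | CO[C@H]1C[C@H](C)Cc2cc(ccc2O[Si](C(C)C)(C(C)C)C(C)C)NC(=O)/C(C)=C/CC[C@H](OC)[C@@H](O)/C(I)=C/[C@H](C)[C@H]1O[Si](C)(C)C(C)(C)C
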